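We follow the left hand.

| flask | left-handed substrate | right-handed substrate | partner | precatalyst | temperature | remark | time |
|---|---|---|---|---|---|---|---|
| epsilon | 13 mM | 13 mM | 44 mM | 20 µM | 35 °C | run made earlier |  |
| alpha | 30 mM | 30 mM | 44 mM | 20 µM | 54 °C | run made earlier |  |
| theta | 20 mM | 20 mM | 44 mM | 30 µM | 35 °C | run made earlier |  |
| spring | 20 mM | 20 mM | 44.0 mM | 20 µM | 58 °C |  | 8.0 min |
| autumn | 20 mM | 20 mM | 44.0 mM | 20 µM | 50 °C |  | 8.0 min |

- epsilon (time / min: left-handed product / %, left-handed substrate / %): 0.833: 0, 49.7; 1.33: 0.7, 49.6; 2.00: 0.5, 49.1; 3.00: 1.4, 49.1; 4.00: 2.0, 48.6; 6.00: 2.7, 47.9; 10.0: 4.1, 45.9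
- alpha (time / min: left-handed product / %, left-handed substrate / %): 0.417: 0.8, 49.7; 0.667: 1.0, 48.5; 0.833: 1.1, 48.0; 1.33: 2.5, 47.4; 2.00: 3.7, 46.5; 3.00: 5.1, 45.2; 5.00: 8.1, 43.3
- theta (time / min: left-handed product / %, left-handed substrate / %): 2.00: 0.9, 49.1; 4.00: 1.6, 48.7; 6.00: 2.5, 47.0; 8.00: 3.4, 46.5; 10.0: 3.9, 46.2

(readings scatter by 0.3 percentage points)

- partner is single-handed; left-handed substrate and right-handed substrate are mirror images of each other, charged as a racemate, each of them at the stated concentration
- steps that have been proposed: partner + left-handed substrate -> left-handed product; partner + right-handed substrate -> right-handed product; partner + precatalyst -> racemization catalyst + spent reagent; left-handed substrate + racemization catalyst <-> right-handed substrate + racemization catalyst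
- the handed part of partner does not stay in what it makes, so the products of the two hands are mirror images too

- which of the two there is more of at the end, spring (right-handed product / left-handed product)
- which of the two there is more of at the end, autumn (right-handed product / left-handed product)
- left-handed product at the end, in percent of the left-handed substrate and right-handed substrate together charged, spring
- left-handed product at the end, in percent of the left-handed substrate and right-handed substrate together charged, autumn

1. Main step alone. We work with the fraction left: if left substrate falls only by the partner step, the fraction left is exp(-k[partner]t), whatever its charge. Left substrate plus left product stays at 50.0 % at the end of epsilon, so left product counts the loss there. Using mean [partner], epsilon gives k = 0.197 L mol⁻¹ min⁻¹ and theta 0.188 L mol⁻¹ min⁻¹, with 0.192 L mol⁻¹ min⁻¹ as their mean. Alpha gives 0.850 L mol⁻¹ min⁻¹.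

2. Temperature. Taking ln k as straight in temperature, a rough stand-in for the Arrhenius line, the left constant, the fraction of left substrate lost per minute per unit of [partner], is 1.16 L mol⁻¹ min⁻¹ in spring and 0.622 L mol⁻¹ min⁻¹ in autumn. With [partner] held at its charge, left product comes to 16.8 % in spring and 9.83 % in autumn.

3. Partner runs down. With mean [partner], the exponent k[partner]t is 0.378 in spring and 0.209 in autumn. Left product drops to 15.7 % in spring and 9.43 % in autumn.

4. Racemization. In alpha the left sum is 50.2 % at 2.00 min but 51.4 % at 5.00 min, an excess of 1.4 percentage points with each reading scattering by 0.3 points. Racemization carries material from the richer substrate to the poorer, so we read this excess as a sign that right substrate stood above left in alpha, with the left hand consumed faster. We therefore expect left product to lead in both flasks. Borrowing that excess, present for about the later part of the run, adds excess times exponent over two, which gives our 16.0 % for spring and 9.58 % for autumn.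

The forecast says right-handed product for spring and right-handed product for autumn, with left product 15.5 % and 9.7 %. It reads the same excess as meaning “right substrate is being depleted faster”. We part from it on the hand.

5. Spring ends with left product 16.0 % against right product 0.136 %, autumn with 9.55 % against 0.0828 %.

    partner + left-handed substrate → left-handed product (k = 0.626 L mol⁻¹ min⁻¹, Ea = 68.0 kJ mol⁻¹)
    partner + right-handed substrate → right-handed product (k = 0.00497 L mol⁻¹ min⁻¹, Ea = 61.0 kJ mol⁻¹)
    partner + precatalyst → racemization catalyst + spent reagent (k = 1.57 L mol⁻¹ min⁻¹, Ea = 67.0 kJ mol⁻¹)
    left-handed substrate + racemization catalyst ⇌ right-handed substrate + racemization catalyst, rate k4*[racemization catalyst]*[left-handed substrate] forward; the back reaction follows from the equilibrium constant (k = 6130 L mol⁻¹ min⁻¹, Ea = 41.0 kJ mol⁻¹)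
    (constants at 50 °C)

In spring the left step uses partner 130 times as fast as the right step at the start, the selectivity factor at that temperature, and 110 times as fast at 8.00 min. In spring, left product taken from the left charge leaves 68.0 % of that charge, against a fraction left of 68.5 % from the left constant. For a neighbouring flask, spring stopped at 5.0 min, the same constant gives 10.8 % left product, and that flask holds 10.8 %.

The runs were computed with made-up constants; noise was put on by code.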